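The route rests on cutting the dihydropyran ring at C4–C4a and O1–C2, which reduces the chroman to symmetric 5-ethynylresorcinol and isoprene. One acid-catalysed operation (Friedel–Crafts prenylation, then Markovnikov ring closure) makes both bonds. It exploits the resorcinol pattern of the benzo ring, where C4a is ortho to the O1-bearing C8a and para to the C7 oxygen, and the slim sp carbon on C5. The precursor is thus only the diol and isoprene. C-Prenylation at C6, a Sonogashira/heteroannulation with an iodosalicylaldehyde, and a hydroboration/Zweifel pair that sets the (R)-configured side chain on benzofuran C7 complete the target.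

Key step: step 2

Remark: chroman positions are numbered O1, C2, C3, C4, C4a, C5–C8, C8a and benzofuran positions O1, C2, C3, C3a, C4–C7, C7a; TBS = tert-butyldimethylsilyl.
Remark: in step 9 the ligand antipode is assigned by analogy with the parent styrene; if the sense of induction is opposite on this substrate, (S)-DTBM-SEGPHOS is used and nothing else changes.

Step 1
Reactants: 1 3,5-dihydroxybenzaldehyde
Product: 2 5-ethynylbenzene-1,3-diol
Conditions: dimethyl (1-diazo-2-oxopropyl)phosphonate, K2CO3, MeOH, 0 °C to rt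
Reagents that add atoms: dimethyl (1-diazo-2-oxopropyl)phosphonate, CC(=O)C(=[N+]=[N-])P(=O)(OC)OC
Why: The Ohira–Bestmann form of the Seyferth–Gilbert homologation turns the aldehyde into the terminal alkyne under K2CO3/MeOH, which the two phenols (as phenoxides meta to the formyl group, not conjugated with it) should tolerate.

Step 2
Reactants: 2 5-ethynylbenzene-1,3-diol; 3 isoprene
Product: 5 5-ethynyl-2,2-dimethyl-3,4-dihydro-2H-chromen-7-ol, via ortho-prenylresorcinol 4 (not isolated)
Conditions: isoprene (1.1 equiv, slow addition), Amberlyst 15 (sulfonic acid resin), THF, 65 °C, sealed tube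
Reagents that add atoms: none
Why: The resin protonates isoprene to the tertiary allylic cation, which alkylates the resorcinol through its primary terminus at a carbon ortho to the alkyne (Friedel–Crafts) to give 4, and reprotonation of the prenyl alkene of 4 gives a tertiary cation that the neighbouring phenol oxygen captures (Markovnikov hydroalkoxylation). The closest known reaction type is the acid-catalysed formal [3+3] chroman annulation of phenols and resorcinols with isoprene. The dihydropyran ring closes in a 6-endo-trig sense, the oxygen adding to the gem-dimethyl alkene carbon. No stereocentre is created. The step needs attack at a carbon ortho to the alkyne rather than at the carbon between the two hydroxyls, and one annulation rather than two: the two wanted positions are equivalent by symmetry, each ortho to one hydroxyl and para to the other with only a linear ethynyl neighbour, whereas the third site is flanked by two oxygens, and limiting, slowly added isoprene is meant to hold back the second annulation. Ring closure is unambiguous because the new prenyl group has only one hydroxyl next to it.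

Step 3
Reactants: 5 5-ethynyl-2,2-dimethyl-3,4-dihydro-2H-chromen-7-ol; 6 prenyl bromide
Product: 7 5-ethynyl-2,2-dimethyl-6-(3-methylbut-2-en-1-yl)-3,4-dihydro-2H-chromen-7-ol
Conditions: NaH (1.1 equiv), toluene, 0 °C; then prenyl bromide, rt
Reagents that add atoms: none
Why: ortho-C-Alkylation of a sodium phenoxide in a non-polar solvent (tight ion pair) should favour C- over O-prenylation and C6 (ortho to the phenoxide oxygen, para to O1) over C8 (between two oxygens), while the non-acidic medium leaves the new prenyl group uncyclised.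

Step 4
Reactants: 7 5-ethynyl-2,2-dimethyl-6-(3-methylbut-2-en-1-yl)-3,4-dihydro-2H-chromen-7-ol
Product: 8 TBS ether of 7 (alkyne fragment)
Conditions: TBSCl, imidazole, DMF, rt
Reagents that add atoms: tert-butyldimethylsilyl chloride, CC(C)(C)[Si](C)(C)Cl
Why: Imidazole-promoted silyl ether formation masks the last phenol so that it cannot consume base, iodine or organolithium later, and the alkyne C–H is untouched.

Step 5
Reactants: 9 2,4,6-trihydroxybenzaldehyde
Product: 10 2-hydroxy-4,6-bis(tert-butyldimethylsilyloxy)benzaldehyde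
Conditions: TBSCl (2.1 equiv), i-Pr2NEt, CH2Cl2, 0 °C
Reagents that add atoms: tert-butyldimethylsilyl chloride, CC(C)(C)[Si](C)(C)Cl
Why: Regioselective silyl ether formation: the 4-OH and one ortho-OH react, whereas the remaining ortho-OH is hydrogen-bonded to the formyl oxygen and should stay free with a hindered amine base and limited silyl chloride.

Step 6
Reactants: 10 2-hydroxy-4,6-bis(tert-butyldimethylsilyloxy)benzaldehyde
Product: 11 2-hydroxy-3-iodo-4,6-bis(tert-butyldimethylsilyloxy)benzaldehyde
Conditions: NIS (1.05 equiv), DMF, 0 °C to rt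
Reagents that add atoms: N-iodosuccinimide, O=C1CCC(=O)N1I
Why: Electrophilic aromatic iodination is directed ortho to the free phenol (C3), the alternative C5 being buried between two bulky silyloxy groups, and neutral NIS leaves the silyl ethers intact.

Step 7
Reactants: 11 2-hydroxy-3-iodo-4,6-bis(tert-butyldimethylsilyloxy)benzaldehyde; 8 TBS ether of 7
Product: 13 tris-TBS 2-(chroman-5-yl)benzofuran-7-carbaldehyde, via ortho-alkynylphenol 12 (not isolated)
Conditions: PdCl2(PPh3)2 (5 mol%), CuI (10 mol%), Et3N, DMF, 70 °C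
Reagents that add atoms: none
Why: Sonogashira coupling gives 12, whose only free hydroxyl then adds 5-endo-dig to the metal-activated alkyne in the same pot (heteroannulation), so the furan oxygen is the one next to the formyl-bearing carbon and the formyl group ends at C7 of the benzofuran.

Step 8
Reactants: 13 tris-TBS 2-(chroman-5-yl)benzofuran-7-carbaldehyde
Product: 14 tris-TBS 7-vinylbenzofuran
Conditions: Ph3PCH3Br, KN(SiMe3)2, THF, 0 °C to rt
Reagents that add atoms: methyltriphenylphosphonium bromide, C[P+](c1ccccc1)(c1ccccc1)c1ccccc1.[Br-]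
Why: Wittig methylenation with the non-stabilised ylide converts the hindered aryl aldehyde into the styrene without touching the silyl ethers or the prenyl group.

Step 9
Reactants: 14 tris-TBS 7-vinylbenzofuran
Product: 15 (S)-configured benzylic pinacol boronate
Conditions: HBpin (1.5 equiv), CuCl (5 mol%), (R)-DTBM-SEGPHOS (5.5 mol%), NaOtBu (10 mol%), toluene, rt
Reagents that add atoms: pinacolborane, CC1(C)OBOC1(C)C
Why: Copper hydride-catalysed Markovnikov hydroboration: the ligated CuH adds face-selectively across the styrenic alkene to a benzylic copper species that exchanges with HBpin with retention, so the chiral bisphosphine sets the (S)-boron-bearing centre, while the trisubstituted prenyl alkene and the benzofuran should not be hydrocuprated.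

Step 10
Reactants: 15 (S)-configured benzylic pinacol boronate
Product: 18 tris-TBS ether of the target, via boronate ate complex 16 (not isolated), via beta-iodoalkyl boronic ester 17 (not isolated)
Conditions: 2-bromopropene, t-BuLi (2 equiv), THF, −78 °C, then 15; I2, MeOH, −78 °C; NaOMe, MeOH, −78 to 0 °C
Reagents that add atoms: 2-bromopropene (delivered as isopropenyllithium), CC(Br)=C
Why: Zweifel olefination: isopropenyllithium forms 16, iodine triggers a stereoretentive 1,2-metallate shift of the benzylic carbon to give 17, and methoxide induces anti-elimination of boron and iodine, so the C–B bond becomes the C–isopropenyl bond with retention and the (S)-boronate gives the (R)-alkene (the descriptor changes only through the priority rules).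

Step 11
Reactants: 18 tris-TBS ether of the target
Product: 19 target
Conditions: Bu4NF, AcOH, THF, 0 °C
Reagents that add atoms: none
Why: Fluoride-mediated desilylation buffered with acetic acid removes all three aryl silyl ethers without strong acid, so the ortho-prenyl and ortho-methylbutenyl phenols cannot cyclise and the stereocentre is untouched.

Compound list
1 | 3,5-dihydroxybenzaldehyde | O=Cc1cc(O)cc(O)c1 | starting material
2 | 5-ethynylbenzene-1,3-diol | C#Cc1cc(O)cc(O)c1 | intermediate
3 | isoprene (2-methylbuta-1,3-diene) | C=CC(C)=C | starting material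
4 | 5-ethynyl-4-(3-methylbut-2-en-1-yl)benzene-1,3-diol | C#Cc1cc(O)cc(O)c1CC=C(C)C | intermediate (not isolated)
5 | 5-ethynyl-2,2-dimethyl-3,4-dihydro-2H-chromen-7-ol | C#Cc1cc(O)cc2OC(C)(C)CCc12 | intermediate
6 | prenyl bromide (1-bromo-3-methylbut-2-ene) | CC(C)=CCBr | starting material
7 | 5-ethynyl-2,2-dimethyl-6-(3-methylbut-2-en-1-yl)-3,4-dihydro-2H-chromen-7-ol | C#Cc1c(CC=C(C)C)c(O)cc2OC(C)(C)CCc12 | intermediate
8 | tert-butyl{[5-ethynyl-2,2-dimethyl-6-(3-methylbut-2-en-1-yl)-3,4-dihydro-2H-chromen-7-yl]oxy}dimethylsilane | C#Cc1c(CC=C(C)C)c(O[Si](C)(C)C(C)(C)C)cc2OC(C)(C)CCc12 | intermediate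
9 | 2,4,6-trihydroxybenzaldehyde | O=Cc1c(O)cc(O)cc1O | starting material
10 | 2-hydroxy-4,6-bis(tert-butyldimethylsilyloxy)benzaldehyde | O=Cc1c(O)cc(O[Si](C)(C)C(C)(C)C)cc1O[Si](C)(C)C(C)(C)C | intermediate
11 | 2-hydroxy-3-iodo-4,6-bis(tert-butyldimethylsilyloxy)benzaldehyde | O=Cc1c(O)c(I)c(O[Si](C)(C)C(C)(C)C)cc1O[Si](C)(C)C(C)(C)C | intermediate
12 | 2-hydroxy-4,6-bis(tert-butyldimethylsilyloxy)-3-{[7-(tert-butyldimethylsilyloxy)-2,2-dimethyl-6-(3-methylbut-2-en-1-yl)-3,4-dihydro-2H-chromen-5-yl]ethynyl}benzaldehyde | O=Cc1c(O)c(C#Cc2c(CC=C(C)C)c(O[Si](C)(C)C(C)(C)C)cc3OC(C)(C)CCc23)c(O[Si](C)(C)C(C)(C)C)cc1O[Si](C)(C)C(C)(C)C | intermediate (not isolated)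
13 | 4,6-bis(tert-butyldimethylsilyloxy)-2-[7-(tert-butyldimethylsilyloxy)-2,2-dimethyl-6-(3-methylbut-2-en-1-yl)-3,4-dihydro-2H-chromen-5-yl]-1-benzofuran-7-carbaldehyde | O=Cc1c(O[Si](C)(C)C(C)(C)C)cc(O[Si](C)(C)C(C)(C)C)c2cc(-c3c(CC=C(C)C)c(O[Si](C)(C)C(C)(C)C)cc4OC(C)(C)CCc34)oc12 | intermediate
14 | 4,6-bis(tert-butyldimethylsilyloxy)-2-[7-(tert-butyldimethylsilyloxy)-2,2-dimethyl-6-(3-methylbut-2-en-1-yl)-3,4-dihydro-2H-chromen-5-yl]-7-ethenyl-1-benzofuran | C=Cc1c(O[Si](C)(C)C(C)(C)C)cc(O[Si](C)(C)C(C)(C)C)c2cc(-c3c(CC=C(C)C)c(O[Si](C)(C)C(C)(C)C)cc4OC(C)(C)CCc34)oc12 | intermediate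
15 | 2-[(1S)-1-{4,6-bis(tert-butyldimethylsilyloxy)-2-[7-(tert-butyldimethylsilyloxy)-2,2-dimethyl-6-(3-methylbut-2-en-1-yl)-3,4-dihydro-2H-chromen-5-yl]-1-benzofuran-7-yl}ethyl]-4,4,5,5-tetramethyl-1,3,2-dioxaborolane | CC1(C)OB(OC1(C)C)[C@@H](C)c1c(O[Si](C)(C)C(C)(C)C)cc(O[Si](C)(C)C(C)(C)C)c2cc(-c3c(CC=C(C)C)c(O[Si](C)(C)C(C)(C)C)cc4OC(C)(C)CCc34)oc12 | intermediate
16 | lithium isopropenyl ate complex of boronate 15 (benzylic centre S, unchanged) | [Li+].C=C(C)[B-]1(OC(C)(C)C(C)(C)O1)[C@@H](C)c1c(O[Si](C)(C)C(C)(C)C)cc(O[Si](C)(C)C(C)(C)C)c2cc(-c3c(CC=C(C)C)c(O[Si](C)(C)C(C)(C)C)cc4OC(C)(C)CCc34)oc12 | intermediate (not isolated)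
17 | pinacol [(3R)-1-iodo-2-methyl-3-(aryl)butan-2-yl]boronate, aryl = the benzofuran-7-yl unit of 15, epimer mixture at C2 | ICC(C)(B1OC(C)(C)C(C)(C)O1)[C@@H](C)c1c(O[Si](C)(C)C(C)(C)C)cc(O[Si](C)(C)C(C)(C)C)c2cc(-c3c(CC=C(C)C)c(O[Si](C)(C)C(C)(C)C)cc4OC(C)(C)CCc34)oc12 | intermediate (not isolated)
18 | 4,6-bis(tert-butyldimethylsilyloxy)-2-[7-(tert-butyldimethylsilyloxy)-2,2-dimethyl-6-(3-methylbut-2-en-1-yl)-3,4-dihydro-2H-chromen-5-yl]-7-[(2R)-3-methylbut-3-en-2-yl]-1-benzofuran | C=C(C)[C@@H](C)c1c(O[Si](C)(C)C(C)(C)C)cc(O[Si](C)(C)C(C)(C)C)c2cc(-c3c(CC=C(C)C)c(O[Si](C)(C)C(C)(C)C)cc4OC(C)(C)CCc34)oc12 | intermediate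
19 | 2-[7-hydroxy-2,2-dimethyl-6-(3-methylbut-2-en-1-yl)-3,4-dihydro-2H-chromen-5-yl]-7-[(2R)-3-methylbut-3-en-2-yl]-1-benzofuran-4,6-diol | C=C(C)[C@@H](C)c1c(O)cc(O)c2cc(-c3c(CC=C(C)C)c(O)cc4c3CCC(C)(C)O4)oc12 | target

Total step count: 11
Longest linear sequence: 9 steps (steps 1, 2, 3, 4, 7, 8, 9, 10, 11)

Steps most likely to fail

Step 2 (key step). Alkylation may occur at the carbon between the two hydroxyls, a second annulation may consume 5, or the free alkyne may be hydrated by the acid. The fallback sets out from 2. Pd(PPh3)4-catalysed O-alkylation with tert-butyl 2-methylbut-3-en-2-yl carbonate (THF, rt) would give 1-ethynyl-3,5-bis[(2-methylbut-3-en-2-yl)oxy]benzene F1. A double aromatic Claisen rearrangement (Eu(fod)3, CHCl3, 50 °C, or toluene, 110 °C) would then deliver both allyl units as prenyl groups ortho to the alkyne, since the meta oxygen and the meta alkyne both steer each migration to that carbon, giving 5-ethynyl-4,6-bis(3-methylbut-2-en-1-yl)benzene-1,3-diol F2. Brief exposure to Amberlyst 15 in CH2Cl2 at rt, stopped at partial conversion, would close one of the two equivalent prenyl/hydroxyl pairs. The fallback comes back to the route at 7, bypassing steps 2 and 3, at the price that the two ring bonds are then made in separate operations.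

Step 3. O-Alkylation, attack at C8 or double alkylation may outrun the wanted C6 prenylation. The fallback sets out from 5. Pd(PPh3)4-catalysed O-alkylation with tert-butyl 2-methylbut-3-en-2-yl carbonate would give 5-ethynyl-2,2-dimethyl-7-[(2-methylbut-3-en-2-yl)oxy]-3,4-dihydro-2H-chromene F3. Aromatic Claisen rearrangement (Eu(fod)3, CHCl3, 50 °C) should then move the allyl unit, with inversion to a prenyl group, to C6, the carbon para to O1 and next to the alkyne. The fallback comes back to the route at 7.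

Step 9. Hydrocupration of the hindered, electron-rich styrene may be slow, facial selectivity may be poor, or the benzylic boronate may protodeboronate. The fallback sets out from 13. Wittig olefination with ethyl 2-(triphenylphosphoranylidene)propanoate (toluene, 90 °C) would give ethyl (2E)-3-(aryl)-2-methylprop-2-enoate F4, aryl being the benzofuran-7-yl unit of 13. Reduction with i-Bu2AlH (CH2Cl2, −78 °C) would give (2E)-3-(aryl)-2-methylprop-2-en-1-ol F5, and MsCl, Et3N, LiCl (DMF, 0 °C) would give the (E)-allylic chloride F6. A copper-catalysed enantioselective SN2' allylic methylation (MeMgBr, CuBr·SMe2, chiral phosphoramidite or Taniaphos ligand of the antipode that gives the R product, CH2Cl2, −78 °C) would deliver methyl to the benzylic carbon. The fallback comes back to the route at 18, bypassing steps 8 to 10.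

Further compounds
F1 | step 2 | 1-ethynyl-3,5-bis[(2-methylbut-3-en-2-yl)oxy]benzene | C#Cc1cc(OC(C)(C)C=C)cc(OC(C)(C)C=C)c1
F2 | step 2 | 5-ethynyl-4,6-bis(3-methylbut-2-en-1-yl)benzene-1,3-diol | C#Cc1c(CC=C(C)C)c(O)cc(O)c1CC=C(C)C
F3 | step 3 | 5-ethynyl-2,2-dimethyl-7-[(2-methylbut-3-en-2-yl)oxy]-3,4-dihydro-2H-chromene | C#Cc1cc(OC(C)(C)C=C)cc2OC(C)(C)CCc12
F4 | step 9 | ethyl (2E)-3-{4,6-bis(tert-butyldimethylsilyloxy)-2-[7-(tert-butyldimethylsilyloxy)-2,2-dimethyl-6-(3-methylbut-2-en-1-yl)-3,4-dihydro-2H-chromen-5-yl]-1-benzofuran-7-yl}-2-methylprop-2-enoate | CCOC(=O)/C(C)=C/c1c(O[Si](C)(C)C(C)(C)C)cc(O[Si](C)(C)C(C)(C)C)c2cc(-c3c(CC=C(C)C)c(O[Si](C)(C)C(C)(C)C)cc4OC(C)(C)CCc34)oc12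
F5 | step 9 | (2E)-3-{4,6-bis(tert-butyldimethylsilyloxy)-2-[7-(tert-butyldimethylsilyloxy)-2,2-dimethyl-6-(3-methylbut-2-en-1-yl)-3,4-dihydro-2H-chromen-5-yl]-1-benzofuran-7-yl}-2-methylprop-2-en-1-ol | OC/C(C)=C/c1c(O[Si](C)(C)C(C)(C)C)cc(O[Si](C)(C)C(C)(C)C)c2cc(-c3c(CC=C(C)C)c(O[Si](C)(C)C(C)(C)C)cc4OC(C)(C)CCc34)oc12
F6 | step 9 | 4,6-bis(tert-butyldimethylsilyloxy)-2-[7-(tert-butyldimethylsilyloxy)-2,2-dimethyl-6-(3-methylbut-2-en-1-yl)-3,4-dihydro-2H-chromen-5-yl]-7-[(1E)-3-chloro-2-methylprop-1-en-1-yl]-1-benzofuran | ClC/C(C)=C/c1c(O[Si](C)(C)C(C)(C)C)cc(O[Si](C)(C)C(C)(C)C)c2cc(-c3c(CC=C(C)C)c(O[Si](C)(C)C(C)(C)C)cc4OC(C)(C)CCc34)oc12
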